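**Assumption:** side-chain carbons are numbered C1'–C16' from the ring; nerol, 1-bromobut-2-yne, trimethyl(prop-1-yn-1-yl)silane and 2-hydroxy-3-methylbenzaldehyde are bought; enantiopurity rests on step 1 (about 90–94 % ee expected for nerol), with chiral-phase chromatography of diol 5 if more is needed.

## Retrosynthetic overview

1. Quinone last: Teuber oxidation of a 2-alkyl-6-methylphenol. No ring is built; the bought benzene ring becomes the quinone in the final step, and the only other ring is a temporary acetonide.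
2. C7'–C8' by B-alkyl Suzuki–Miyaura coupling of an East alkylborane (C8'–C16', both stereocentres) with a West (E)-2-iodoalkene (arene + C1'–C7').
3. East: Sharpless epoxidation of nerol (only the allylic alkene reacts), then one-pot Payne rearrangement / sulfonium-ylide homologation. C11' is retained and C10' inverted, giving (10'R,11'R) and the vinyl handle.
4. West: both E-alkenes come from alkynes. Negishi carboalumination of hepta-1,5-diyne plus benzylic cross-coupling forms C1'–C2'; hydrozirconation–iodination sets C6'=C7'.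
5. Avoided on purpose: aryl-metal + polyprenyl bromide (aryl–C1') and asymmetric dihydroxylation of a polyene.

## Route

**Step 1**
Reactants: 1 nerol [(2Z)-3,7-dimethylocta-2,6-dien-1-ol]
Product: 2 [(2S,3R)-3-methyl-3-(4-methylpent-3-en-1-yl)oxiran-2-yl]methanol
Conditions: Ti(OiPr)4 (10 mol %), L-(+)-diethyl tartrate (12 mol %), t-BuOOH (2 equiv, in decane), 4 Å MS, CH2Cl2, −20 °C
Reagents that add atoms: tert-butyl hydroperoxide, CC(C)(C)OO
Why: Katsuki–Sharpless asymmetric epoxidation is directed by the allylic hydroxyl, so only the C2–C3 alkene reacts, and L-(+)-tartrate delivers oxygen to the face that gives 2S, which for the Z-alkene of nerol means (2S,3R), so the future C11' is already R.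

**Step 2**
Reactants: 2 [(2S,3R)-3-methyl-3-(4-methylpent-3-en-1-yl)oxiran-2-yl]methanol
Product: 5 (3R,4R)-4,8-dimethylnona-1,7-diene-3,4-diol, via Payne epoxide 3 (not isolated), via sulfonium betaine 4 (not isolated)
Conditions: Me3S+ I− (5 equiv), n-BuLi (4.8 equiv), THF, −10 °C → rt
Reagents that add atoms: trimethylsulfonium iodide, C[S+](C)C.[I-]
Why: Tandem Payne rearrangement / Corey–Chaykovsky-ylide homologation of an epoxide to an allylic alcohol, in which the alkoxide of 2 attacks C2 with inversion (future C10' becomes R, C11' untouched) to give terminal epoxide 3, the ylide opens only its unhindered CH2, and β-elimination of dimethyl sulfide from betaine 4 leaves the vinyl group.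

**Step 3**
Reactants: 5 (3R,4R)-4,8-dimethylnona-1,7-diene-3,4-diol
Product: 6 (4R,5R)-5-ethenyl-2,2,4-trimethyl-4-(4-methylpent-3-en-1-yl)-1,3-dioxolane
Conditions: Me2C(OMe)2, PPTS (cat.), CH2Cl2, rt
Reagents that add atoms: 2,2-dimethoxypropane, COC(C)(C)OC
Why: Acid-catalysed transketalisation (acetonide formation) masks both hydroxyls for the hydroboration and the basic coupling without touching either stereocentre.

**Step 4**
Reactants: 7 1-bromobut-2-yne; 8 trimethyl(prop-1-yn-1-yl)silane
Product: 10 hepta-1,5-diyn-1-yl(trimethyl)silane, via lithiated silylpropyne 9 (not isolated)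
Conditions: 8, n-BuLi, TMEDA, THF, −78 → −20 °C; then 7, −78 °C → rt
Reagents that add atoms: none
Why: Corey–Kirst propargylation, in which the lithiated 1-silylpropyne reacts at its CH2 terminus in an SN2 displacement of the primary propargylic bromide to give the 1,5-diyne.

**Step 5**
Reactants: 10 hepta-1,5-diyn-1-yl(trimethyl)silane
Product: 11 hepta-1,5-diyne
Conditions: K2CO3 (cat.), MeOH, rt; volatile product distilled and kept as a solution in ClCH2CH2Cl
Reagents that add atoms: none
Why: Base-catalysed protodesilylation of the C(sp)–Si bond frees the terminal alkyne for carbometalation while the internal alkyne is inert.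

**Step 6**
Reactants: 12 2-hydroxy-3-methylbenzaldehyde
Product: 13 2-(methoxymethoxy)-3-methylbenzaldehyde
Conditions: MeOCH2Cl, i-Pr2NEt, CH2Cl2, 0 °C → rt
Reagents that add atoms: chloromethyl methyl ether, COCCl
Why: O-alkylation of the phenol (MOM protection) gives an acetal that survives hydride, organometallic and basic steps and is removed later together with the acetonide.

**Step 7**
Reactants: 13 2-(methoxymethoxy)-3-methylbenzaldehyde
Product: 14 [2-(methoxymethoxy)-3-methylphenyl]methanol
Conditions: NaBH4, MeOH, 0 °C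
Reagents that add atoms: none
Why: Borohydride reduction of the aryl aldehyde gives the benzylic alcohol and leaves the MOM acetal intact.

**Step 8**
Reactants: 14 [2-(methoxymethoxy)-3-methylphenyl]methanol
Product: 15 1-(chloromethyl)-2-(methoxymethoxy)-3-methylbenzene
Conditions: PPh3, N-chlorosuccinimide, THF, 0 °C → rt
Reagents that add atoms: N-chlorosuccinimide, ClN1C(=O)CCC1=O
Why: Appel-type chlorination converts the benzylic alcohol to the chloride under neutral conditions that spare the acid-labile MOM group.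

**Step 9**
Reactants: 11 hepta-1,5-diyne; 15 1-(chloromethyl)-2-(methoxymethoxy)-3-methylbenzene
Product: 17 2-(methoxymethoxy)-1-methyl-3-[(2E)-3-methyloct-2-en-6-yn-1-yl]benzene, via alkenylalane 16 (not isolated)
Conditions: 11, Me3Al (2 equiv), Cp2ZrCl2 (20 mol %), ClCH2CH2Cl, 0 °C → rt; volatiles removed in vacuo; then 15, Pd(PPh3)4 (5 mol %), THF, rt
Reagents that add atoms: trimethylaluminium, C[Al](C)C
Why: Negishi zirconium-catalysed carboalumination adds methyl and aluminium syn across the terminal alkyne only (the internal alkyne reacts far more slowly), fixing the E geometry of C2'=C3', and the alkenylalane then cross-couples with the benzylic chloride under zerovalent palladium with retention to form C1'–C2'.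

**Step 10**
Reactants: 17 2-(methoxymethoxy)-1-methyl-3-[(2E)-3-methyloct-2-en-6-yn-1-yl]benzene
Product: 19 1-[(2E,6E)-7-iodo-3-methylocta-2,6-dien-1-yl]-2-(methoxymethoxy)-3-methylbenzene, via alkenylzirconocene 18 (not isolated)
Conditions: Cp2Zr(H)Cl (2 equiv), THF, 50 °C; then I2, THF, 0 °C
Reagents that add atoms: iodine, II
Why: Hydrozirconation–iodination, in which syn addition of Zr–H under equilibrating conditions places zirconium on the methyl-bearing carbon of the 2-alkyne and iodinolysis with retention gives the (E)-2-iodoalkene that encodes the C6'=C7' geometry.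

**Step 11**
Reactants: 6 (4R,5R)-5-ethenyl-2,2,4-trimethyl-4-(4-methylpent-3-en-1-yl)-1,3-dioxolane; 19 1-[(2E,6E)-7-iodo-3-methylocta-2,6-dien-1-yl]-2-(methoxymethoxy)-3-methylbenzene
Product: 21 (4R,5R)-5-{(3E,7E)-9-[2-(methoxymethoxy)-3-methylphenyl]-3,7-dimethylnona-3,7-dien-1-yl}-2,2,4-trimethyl-4-(4-methylpent-3-en-1-yl)-1,3-dioxolane, via alkylborane 20 (not isolated)
Conditions: 6, 9-borabicyclo[3.3.1]nonane dimer, THF, rt; then 19, PdCl2(dppf) (5 mol %), AsPh3, aq Cs2CO3, DMF, rt
Reagents that add atoms: none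
Why: B-alkyl Suzuki–Miyaura coupling, in which 9-borabicyclo[3.3.1]nonane hydroborates only the monosubstituted vinyl group at its terminus and the alkylborane couples with the alkenyl iodide with retention of the E geometry, forging C7'–C8' without touching the stereocentres.

**Step 12**
Reactants: 21 (4R,5R)-5-{(3E,7E)-9-[2-(methoxymethoxy)-3-methylphenyl]-3,7-dimethylnona-3,7-dien-1-yl}-2,2,4-trimethyl-4-(4-methylpent-3-en-1-yl)-1,3-dioxolane
Product: 22 2-[(2E,6E,10R,11R)-10,11-dihydroxy-3,7,11,15-tetramethylhexadeca-2,6,14-trien-1-yl]-6-methylphenol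
Conditions: 3 M aq HCl, THF, 40 °C
Reagents that add atoms: none
Why: Acid-catalysed acetal hydrolysis removes the acetonide and the aryl MOM ether in one operation under conditions too mild for chroman formation or pinacol rearrangement.

**Step 13**
Reactants: 22 2-[(2E,6E,10R,11R)-10,11-dihydroxy-3,7,11,15-tetramethylhexadeca-2,6,14-trien-1-yl]-6-methylphenol
Product: 23 2-[(2E,6E,10R,11R)-10,11-dihydroxy-3,7,11,15-tetramethylhexadeca-2,6,14-trien-1-yl]-6-methylcyclohexa-2,5-diene-1,4-dione
Conditions: (KSO3)2NO (2.5 equiv), KH2PO4 buffer (pH 6), acetone/H2O, rt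
Reagents that add atoms: potassium nitrosodisulfonate, [K+].[K+].[O]N(S(=O)(=O)[O-])S(=O)(=O)[O-]
Why: Teuber oxidation, in which one nitrosodisulfonate radical abstracts the phenolic hydrogen and a second adds at the free para position to give the 2,6-disubstituted 1,4-benzoquinone directly, leaving the diol and the trisubstituted alkenes alone.

## Compound list

1 | nerol, (2Z)-3,7-dimethylocta-2,6-dien-1-ol | CC(C)=CCC/C(C)=C\CO | starting material
2 | [(2S,3R)-3-methyl-3-(4-methylpent-3-en-1-yl)oxiran-2-yl]methanol | CC(C)=CCC[C@@]1(C)O[C@H]1CO | intermediate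
3 | (2R)-6-methyl-2-[(2R)-oxiran-2-yl]hept-5-en-2-ol | CC(C)=CCC[C@@](C)(O)[C@H]1CO1 | intermediate
4 | (3R,4R)-1-(dimethylsulfonio)-4-hydroxy-4,8-dimethylnon-7-en-3-olate | CC(C)=CCC[C@@](C)(O)[C@H]([O-])CC[S+](C)C | intermediate
5 | (3R,4R)-4,8-dimethylnona-1,7-diene-3,4-diol | CC(C)=CCC[C@@](C)(O)[C@H](O)C=C | intermediate
6 | (4R,5R)-5-ethenyl-2,2,4-trimethyl-4-(4-methylpent-3-en-1-yl)-1,3-dioxolane | CC(C)=CCC[C@@]1(C)OC(C)(C)O[C@@H]1C=C | intermediate
7 | 1-bromobut-2-yne | CC#CCBr | starting material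
8 | trimethyl(prop-1-yn-1-yl)silane | CC#C[Si](C)(C)C | starting material
9 | [3-(trimethylsilyl)prop-2-yn-1-yl]lithium | [Li]CC#C[Si](C)(C)C | intermediate
10 | hepta-1,5-diyn-1-yl(trimethyl)silane | CC#CCCC#C[Si](C)(C)C | intermediate
11 | hepta-1,5-diyne | CC#CCCC#C | intermediate
12 | 2-hydroxy-3-methylbenzaldehyde | Cc1cccc(C=O)c1O | starting material
13 | 2-(methoxymethoxy)-3-methylbenzaldehyde | COCOc1c(C)cccc1C=O | intermediate
14 | [2-(methoxymethoxy)-3-methylphenyl]methanol | COCOc1c(C)cccc1CO | intermediate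
15 | 1-(chloromethyl)-2-(methoxymethoxy)-3-methylbenzene | COCOc1c(C)cccc1CCl | intermediate
16 | dimethyl[(1E)-2-methylhept-1-en-5-yn-1-yl]alane | C[Al](C)/C=C(\C)CCC#CC | intermediate
17 | 2-(methoxymethoxy)-1-methyl-3-[(2E)-3-methyloct-2-en-6-yn-1-yl]benzene | COCOc1c(C)cccc1C/C=C(\C)CCC#CC | intermediate
18 | chlorobis(cyclopentadienyl){(2E,6E)-8-[2-(methoxymethoxy)-3-methylphenyl]-6-methylocta-2,6-dien-2-yl}zirconium | COCOc1c(C)cccc1C/C=C(\C)CC/C=C(\C)[Zr](Cl)(C1C=CC=C1)C1C=CC=C1 | intermediate
19 | 1-[(2E,6E)-7-iodo-3-methylocta-2,6-dien-1-yl]-2-(methoxymethoxy)-3-methylbenzene | COCOc1c(C)cccc1C/C=C(\C)CC/C=C(\C)I | intermediate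
20 | 9-{2-[(4R,5R)-2,2,5-trimethyl-5-(4-methylpent-3-en-1-yl)-1,3-dioxolan-4-yl]ethyl}-9-borabicyclo[3.3.1]nonane | CC(C)=CCC[C@@]1(C)OC(C)(C)O[C@@H]1CCB1C2CCCC1CCC2 | intermediate
21 | (4R,5R)-5-{(3E,7E)-9-[2-(methoxymethoxy)-3-methylphenyl]-3,7-dimethylnona-3,7-dien-1-yl}-2,2,4-trimethyl-4-(4-methylpent-3-en-1-yl)-1,3-dioxolane | CC(C)=CCC[C@@]1(C)OC(C)(C)O[C@@H]1CC/C(C)=C/CC/C(C)=C/Cc1cccc(C)c1OCOC | intermediate
22 | 2-[(2E,6E,10R,11R)-10,11-dihydroxy-3,7,11,15-tetramethylhexadeca-2,6,14-trien-1-yl]-6-methylphenol | CC(C)=CCC[C@@](C)(O)[C@H](O)CC/C(C)=C/CC/C(C)=C/Cc1cccc(C)c1O | intermediate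
23 | 2-[(2E,6E,10R,11R)-10,11-dihydroxy-3,7,11,15-tetramethylhexadeca-2,6,14-trien-1-yl]-6-methylcyclohexa-2,5-diene-1,4-dione | CC(C)=CCC[C@@](C)(O)[C@H](O)CC/C(C)=C/CC/C(C)=C/CC1=CC(=O)C=C(C)C1=O | target

## Step count and risks

Total steps: 13. Longest linear sequence: 8 steps (12 → 13 → 14 → 15 → 17 → 19 → 21 → 22 → 23).

**Most likely to fail: step 2.** The Payne equilibrium of a 3,3-disubstituted epoxy alcohol lies far on the side of 2, and the ylide must intercept the small amount of 3. The fallback sets out from 1 and comes back at 3, making the terminal epoxide without a Payne step. Nerol 1 is epoxidised with the mirror-image catalyst (Ti(OiPr)4, D-(−)-diethyl tartrate, t-BuOOH) to [(2R,3S)-3-methyl-3-(4-methylpent-3-en-1-yl)oxiran-2-yl]methanol F1. Dilute HClO4 in THF/H2O opens F1 at the tertiary carbon with inversion to (2R,3R)-3,7-dimethyloct-6-ene-1,2,3-triol F2. TsCl in pyridine at 0 °C sulfonylates only the primary hydroxyl to give (2R,3R)-2,3-dihydroxy-3,7-dimethyloct-6-en-1-yl 4-methylbenzenesulfonate F3, and K2CO3 in MeOH closes F3 to epoxide 3, now isolated. Compound 3 then needs only the ylide opening of a simple monosubstituted epoxide (Me3S+ I−, n-BuLi) to reach 5.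

**Second: step 9.** The selective mono-carboalumination of a diyne, and the coupling of an aluminium reagent with a MOM-bearing benzylic chloride, could each give trouble (methyl transfer, acetal cleavage). The fallback sets out from 16 and comes back at 17, replacing the C1'–C2' coupling by the classical aryl–C1' bond. Alane 16 is converted with n-BuLi into lithium butyl(dimethyl)[(1E)-2-methylhept-1-en-5-yn-1-yl]alanate F4 and trapped with paraformaldehyde to give (2E)-3-methyloct-2-en-6-yn-1-ol F5, which CBr4/PPh3 turns into (2E)-1-bromo-3-methyloct-2-en-6-yne F6. Separately, 1-(methoxymethoxy)-2-methylbenzene F7 (from o-cresol, MeOCH2Cl and i-Pr2NEt) is lithiated at its only free ortho position (n-BuLi, TMEDA, Et2O, 0 °C) to [2-(methoxymethoxy)-3-methylphenyl]lithium F8. In the presence of CuBr·SMe2, F8 displaces the bromide of F6 at the primary carbon to give 17.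

**Third: step 10.** Hydrozirconation of a 2-alkyne gives a small amount of the 3-iodo regioisomer, which is hard to separate. The fallback sets out from 9 and comes back at 19, using silicon to make the hydrometalation regiospecific. Lithio species 9 is alkylated with propargyl bromide to hexa-1,5-diyn-1-yl(trimethyl)silane F9. Carboalumination as in step 9 (the silylalkyne is inert) gives dimethyl[(1E)-2-methyl-6-(trimethylsilyl)hex-1-en-5-yn-1-yl]alane F10, which couples with 15 under Pd(PPh3)4 to {(5E)-7-[2-(methoxymethoxy)-3-methylphenyl]-5-methylhept-5-en-1-yn-1-yl}trimethylsilane F11. i-Bu2AlH in heptane at 50 °C adds with aluminium on the silicon-bearing carbon and net trans geometry to give bis(2-methylpropyl){(1E,5E)-7-[2-(methoxymethoxy)-3-methylphenyl]-5-methyl-1-(trimethylsilyl)hepta-1,5-dien-1-yl}alane F12. MeLi converts it into lithium methylbis(2-methylpropyl){(1E,5E)-7-[2-(methoxymethoxy)-3-methylphenyl]-5-methyl-1-(trimethylsilyl)hepta-1,5-dien-1-yl}alanate F13, and MeI methylates the C–Al bond with retention to {(2E,6E)-8-[2-(methoxymethoxy)-3-methylphenyl]-6-methylocta-2,6-dien-2-yl}trimethylsilane F14. N-Iodosuccinimide in MeCN then replaces silicon by iodine with retention to give 19.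

## Further compounds

F1 | step 2 | [(2R,3S)-3-methyl-3-(4-methylpent-3-en-1-yl)oxiran-2-yl]methanol | CC(C)=CCC[C@]1(C)O[C@@H]1CO
F2 | step 2 | (2R,3R)-3,7-dimethyloct-6-ene-1,2,3-triol | CC(C)=CCC[C@@](C)(O)[C@H](O)CO
F3 | step 2 | (2R,3R)-2,3-dihydroxy-3,7-dimethyloct-6-en-1-yl 4-methylbenzenesulfonate | CC(C)=CCC[C@@](C)(O)[C@H](O)COS(=O)(=O)c1ccc(C)cc1
F4 | step 9 | lithium butyl(dimethyl)[(1E)-2-methylhept-1-en-5-yn-1-yl]alanate | [Li+].CCCC[Al-](C)(C)/C=C(\C)CCC#CC
F5 | step 9 | (2E)-3-methyloct-2-en-6-yn-1-ol | CC#CCC/C(C)=C/CO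
F6 | step 9 | (2E)-1-bromo-3-methyloct-2-en-6-yne | CC#CCC/C(C)=C/CBr
F7 | step 9 | 1-(methoxymethoxy)-2-methylbenzene | COCOc1ccccc1C
F8 | step 9 | [2-(methoxymethoxy)-3-methylphenyl]lithium | [Li]c1cccc(C)c1OCOC
F9 | step 10 | hexa-1,5-diyn-1-yl(trimethyl)silane | C#CCCC#C[Si](C)(C)C
F10 | step 10 | dimethyl[(1E)-2-methyl-6-(trimethylsilyl)hex-1-en-5-yn-1-yl]alane | C[Al](C)/C=C(\C)CCC#C[Si](C)(C)C
F11 | step 10 | {(5E)-7-[2-(methoxymethoxy)-3-methylphenyl]-5-methylhept-5-en-1-yn-1-yl}trimethylsilane | COCOc1c(C)cccc1C/C=C(\C)CCC#C[Si](C)(C)C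
F12 | step 10 | bis(2-methylpropyl){(1E,5E)-7-[2-(methoxymethoxy)-3-methylphenyl]-5-methyl-1-(trimethylsilyl)hepta-1,5-dien-1-yl}alane | COCOc1c(C)cccc1C/C=C(\C)CC/C=C(\[Al](CC(C)C)CC(C)C)[Si](C)(C)C
F13 | step 10 | lithium methylbis(2-methylpropyl){(1E,5E)-7-[2-(methoxymethoxy)-3-methylphenyl]-5-methyl-1-(trimethylsilyl)hepta-1,5-dien-1-yl}alanate | [Li+].COCOc1c(C)cccc1C/C=C(\C)CC/C=C(\[Al-](C)(CC(C)C)CC(C)C)[Si](C)(C)C
F14 | step 10 | {(2E,6E)-8-[2-(methoxymethoxy)-3-methylphenyl]-6-methylocta-2,6-dien-2-yl}trimethylsilane | COCOc1c(C)cccc1C/C=C(\C)CC/C=C(\C)[Si](C)(C)C
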